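- At the first reading, 0.500 d, E stands at 0 % in Tuesday's run and 0 % in Monday's, and Q shows no trend afterwards, so each run is read by its mean Q: 42.9 % on Tuesday, 22.5 % on Monday.

in all of them: E 11 mM
- Tuesday's: J 1.1 equiv; G 0.72 equiv; run made earlier
- Monday's: J 1.1 equiv; G 2.7 equiv; run made earlier
- summer: J 1.10 equiv; G 0.600 equiv; time 6.0 d
- noon: J 1.10 equiv; G 1.20 equiv; time 6.0 d
- dawn: J 1.10 equiv; G 2.00 equiv; time 6.0 d

| run | time / d | Q / % | E / % |
|---|---|---|---|
| Tuesday's | 0.500 | 44.5 | 0 |
| Tuesday's | 1.04 | 42.3 | 0 |
| Tuesday's | 1.67 | 42.0 | 1.9 |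
| Tuesday's | 2.08 | 40.3 | 0 |
| Tuesday's | 2.50 | 44.2 | 1.5 |
| Tuesday's | 3.00 | 44.4 | 0 |
| Monday's | 0.500 | 23.6 | 0 |
| Monday's | 1.04 | 23.9 | 1.0 |
| Monday's | 1.67 | 21.2 | 0.6 |
| Monday's | 2.08 | 23.5 | 0 |
| Monday's | 2.50 | 20.4 | 0.1 |
| Monday's | 3.00 | 22.2 | 0 |

(readings scatter by 1 percentage point)

- "hardly changes" means that all values lie within two and a half points (for a concentration: within two and a half percent of the largest)

1. amount of Q at the end, in percent of the E charged for summer, noon, dawn, in this order
2. how that number moves from the first to the last of them (hardly changes / falls, then rises / rises, then falls / falls all the way / rises all the way)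

- Counting each charged E once, as Q or as lost, gives the odds (a selectivity): Q over the rest, 0.753 on Tuesday and 0.290 on Monday, lower with more G.
- Tuesday's 0.542 is the loaded odds S, the odds times the equivalents of G charged; Monday's S is higher, 0.782. For a charge G, Q is then S/(S+G).
- The reckoning here, unlike the forecast, assumes that with more G the odds never rise and S never falls, as between these two runs. Flat odds bound one side and flat S the other.
- Summer: from 42.9 % to 47.5 %.
- Noon: from 31.1 % to 39.5 %.
- Dawn: from 22.5 % to 28.1 %.
- A straight line through both runs, log odds falling against log G with a slope of size 0.722 (its sign is minus), tightens this to 46.2 %, 34.2 % and 26.5 %, falling all the way.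
- The forecast gives 39 %, 44 % and 27 %, shape "rises, then falls", with noon “just past a peak near 1 equiv”. Its summer lies under the bracket, its noon over it, and its dawn inside.
- The flask gives 44.7 %, 35.0 % and 26.8 %, shape "falls all the way", each inside its bracket.

    G + L → X (k = 150 M⁻¹ h⁻¹)
    J + L → Q (k = 200 M⁻¹ h⁻¹)
    J → D (k = 0.480 h⁻¹)
    E → L (k = 0.790 h⁻¹)

- In summer at 0.0366 d, G takes L at 0.67 of the rate at which J takes it. At that moment J goes to D at 1.2 of the rate at which it goes to Q. Summer ends with S at 0.485, under Tuesday's, and dawn ends with S at 0.732, between Tuesday's and Monday's.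

The data were computed from invented constants; scatter was added.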